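**Retrosynthetic overview**

1. Target 25 ⇐ C18 desilylation; C12–C13 bond by hydroboration/B-alkyl Suzuki coupling of C9-vinyl compound 21 with chloroprene; 21 ⇐ Wittig on aldehyde 20 ⇐ hydroxy acid 18.
2. 18 ⇐ Diels–Alder adduct 15 by Markovnikov hydration of the 8(17)-methylene (sets C8) and hydrogenation of C5=C6 (sets C5, trans ring fusion).
3. Key step: ring B by a silicon-tethered type 2 intramolecular Diels–Alder reaction of ring-A diene 10 with buta-2,3-dienoic acid 11; the tether through O18 sets C9 and C10.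
4. Ring A comes first, from (R)-carvone: C4 by two α′-alkylations (second one trans to isopropenyl), C3 acetate by Criegee rearrangement of the isopropenyl group (retention), diene by enol triflate/Stille coupling.

Assumption: labdane numbering (C1–C20; C18 is the oxygenated carbon on C4, C19 the C4 methyl) is used for all intermediates, and α means the face of the C10 methyl group, β the opposite face.

**Route**

Step 1
Reactants: 1 (R)-(−)-carvone
Product: 2 (5R,6S)-2,6-dimethyl-5-(prop-1-en-2-yl)cyclohex-2-en-1-one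
Conditions: LiN(i-Pr)2, THF, −78 °C; MeI, −78 → 0 °C
Reagents that add atoms: iodomethane (CI)
Why: Kinetic α′-deprotonation and enolate alkylation install the future C19 methyl; the trans isomer shown predominates, and the C6 configuration is erased again by enolisation in step 2.

Step 2
Reactants: 2 (5R,6S)-2,6-dimethyl-5-(prop-1-en-2-yl)cyclohex-2-en-1-one
Product: 4 (5S,6R)-2,6-dimethyl-5-(prop-1-en-2-yl)-6-[(triethylsilyloxy)methyl]cyclohex-2-en-1-one, via lithium aldolate 3 (not isolated)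
Conditions: LiN(i-Pr)2, THF, −78 °C; HCHO (gas), −78 °C; Et3SiCl, −78 → 0 °C
Reagents that add atoms: formaldehyde (C=O); chlorotriethylsilane (CC[Si](Cl)(CC)CC)
Why: Aldol addition of the re-formed C6 enolate to monomeric formaldehyde occurs on the face opposite the neighbouring isopropenyl group, which fixes the quaternary centre (future C4: CH2O trans, CH3 cis to isopropenyl), and the lithium aldolate is capped in the same flask by O-silylation.

Step 3
Reactants: 4 (5S,6R)-2,6-dimethyl-5-(prop-1-en-2-yl)-6-[(triethylsilyloxy)methyl]cyclohex-2-en-1-one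
Product: 6 (1R,2S)-2,4-dimethyl-3-oxo-2-[(triethylsilyloxy)methyl]cyclohex-4-en-1-yl acetate, via methoxy hydroperoxide 5 (not isolated)
Conditions: O3, CH2Cl2/MeOH, −78 °C; then Ac2O, Et3N, DMAP (cat.), 0 °C → rt
Reagents that add atoms: ozone (O=[O+][O-]); methanol (CO)
Why: Ozonolysis cleaves only the electron-rich isopropenyl alkene, methanol traps the carbonyl oxide as the α-methoxy hydroperoxide, and acetylation triggers a Criegee rearrangement in which the ring carbon migrates to oxygen with retention, so the bought stereocentre becomes the C3 acetate (the quaternary C4 blocks β-elimination).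

Step 4
Reactants: 6 (1R,2S)-2,4-dimethyl-3-oxo-2-[(triethylsilyloxy)methyl]cyclohex-4-en-1-yl acetate
Product: 8 (1R,2S)-2,4-dimethyl-2-[(triethylsilyloxy)methyl]-3-(trifluoromethylsulfonyloxy)cyclohex-3-en-1-yl acetate, via lithium enolate 7 (not isolated)
Conditions: LiBH(s-Bu)3, THF, −78 °C; then N-(5-chloropyridin-2-yl)bis(trifluoromethanesulfonimide), −78 → 0 °C
Reagents that add atoms: N-(5-chloropyridin-2-yl)bis(trifluoromethanesulfonimide) (O=S(=O)(N(c1ccc(Cl)cn1)S(=O)(=O)C(F)(F)F)C(F)(F)F)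
Why: Conjugate hydride reduction of the β-unsubstituted enone gives the tetrasubstituted enolate regiospecifically, and O-triflation (enol triflate formation) fixes the C5=C10 double bond while the acetate survives at −78 °C.

Step 5
Reactants: 8 (1R,2S)-2,4-dimethyl-2-[(triethylsilyloxy)methyl]-3-(trifluoromethylsulfonyloxy)cyclohex-3-en-1-yl acetate
Product: 10 (1R,2S)-3-ethenyl-2-(hydroxymethyl)-2,4-dimethylcyclohex-3-en-1-yl acetate, via triethylsilyl diene 9 (not isolated)
Conditions: CH2=CHSnBu3, Pd(PPh3)4 (5 mol %), LiCl, THF, 65 °C; then AcOH/THF/H2O, rt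
Reagents that add atoms: tributyl(vinyl)stannane (C=C[Sn](CCCC)(CCCC)CCCC)
Why: Stille coupling of the hindered enol triflate builds the 2-methyl-1-vinylcyclohexene diene, and mild acid hydrolysis then removes the primary triethylsilyl ether without acyl migration.

Step 6
Reactants: 10 (1R,2S)-3-ethenyl-2-(hydroxymethyl)-2,4-dimethylcyclohex-3-en-1-yl acetate; 11 buta-2,3-dienoic acid
Product: 15 3α-acetoxy-18-[diisopropyl(methoxy)silyloxy]-12,13,14,15,16-pentanorlabda-5,8(17)-dien-11-oic acid, via chlorosilyl ether 12 (not isolated), via silyl ester triene 13 (not isolated), via bridged cycloadduct 14 (not isolated)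
Conditions: i-Pr2SiCl2, imidazole, CH2Cl2, 0 °C; then 11, imidazole, rt; PhMe (0.01 M), BHT, 110 °C; then MeOH, rt
Reagents that add atoms: dichlorodiisopropylsilane (CC(C)[Si](Cl)(Cl)C(C)C); methanol (CO)
Why: A disposable diisopropylsilyl tether (silyl ether to O18, silyl ester to the dienophile) forces a type 2 intramolecular Diels–Alder reaction of the allenoate on the β face defined by the C4 hydroxymethyl group, the carboxyl-bearing carbon bonding to C10 with the carboxyl endo, which forms ring B, sets C10 (methyl α) and C9 (carboxyl β), leaves the 8(17) exocyclic methylene, and methanolysis of the silyl ester then frees the acid.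

Step 7
Reactants: 15 3α-acetoxy-18-[diisopropyl(methoxy)silyloxy]-12,13,14,15,16-pentanorlabda-5,8(17)-dien-11-oic acid
Product: 17 3α-acetoxy-8β-hydroxy-18-[diisopropyl(methoxy)silyloxy]-12,13,14,15,16-pentanorlabd-5-en-11-oic acid, via organomercurial 16 (not isolated)
Conditions: Hg(OAc)2, THF/H2O, rt; then NaBH4, aq NaOH, 0 °C (5 min)
Reagents that add atoms: water (O)
Why: Oxymercuration–demercuration hydrates only the unhindered 1,1-disubstituted exocyclic alkene in the Markovnikov sense, water (assisted by the neighbouring β carboxyl) attacking C8 from the β face opposite the axial C10 methyl, which gives 8β-OH and the new C17 methyl α.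

Step 8
Reactants: 17 3α-acetoxy-8β-hydroxy-18-[diisopropyl(methoxy)silyloxy]-12,13,14,15,16-pentanorlabd-5-en-11-oic acid
Product: 18 3α-acetoxy-8β-hydroxy-18-[diisopropyl(methoxy)silyloxy]-12,13,14,15,16-pentanorlabdan-11-oic acid (5β-H)
Conditions: H2 (4 atm), Pd/C (10 %), EtOAc, rt
Reagents that add atoms: none
Why: Heterogeneous hydrogenation delivers hydrogen to the β face of C5=C6 because the α face is blocked by the axial methyl groups on C4 and C10 (and the β hydroxyl and carboxyl groups anchor the substrate to the catalyst), giving the trans-fused decalin.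

Step 9
Reactants: 18 3α-acetoxy-8β-hydroxy-18-[diisopropyl(methoxy)silyloxy]-12,13,14,15,16-pentanorlabdan-11-oic acid
Product: 19 3α-acetoxy-18-[diisopropyl(methoxy)silyloxy]-12,13,14,15,16-pentanorlabdane-8β,11-diol
Conditions: BH3·SMe2, THF, 0 °C → rt; MeOH quench
Reagents that add atoms: none
Why: Borane reduction is chemoselective for the carboxylic acid (via the acyloxyborane) over the secondary acetate and the silyl ether.

Step 10
Reactants: 19 3α-acetoxy-18-[diisopropyl(methoxy)silyloxy]-12,13,14,15,16-pentanorlabdane-8β,11-diol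
Product: 20 3α-acetoxy-8β-hydroxy-18-[diisopropyl(methoxy)silyloxy]-12,13,14,15,16-pentanorlabdan-11-al
Conditions: TEMPO (cat.), PhI(OAc)2, CH2Cl2, rt
Reagents that add atoms: none
Why: Nitroxyl-catalysed oxidation converts only the primary alcohol into the aldehyde under near-neutral conditions, avoiding retro-aldol cleavage and epimerisation at C9.

Step 11
Reactants: 20 3α-acetoxy-8β-hydroxy-18-[diisopropyl(methoxy)silyloxy]-12,13,14,15,16-pentanorlabdan-11-al
Product: 21 3α-acetoxy-18-[diisopropyl(methoxy)silyloxy]-13,14,15,16-tetranorlabd-11-en-8β-ol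
Conditions: Ph3PCH3Br, KN(SiMe3)2, THF, 0 °C; then 20, −78 → 0 °C
Reagents that add atoms: methyltriphenylphosphonium bromide (C[P+](c1ccccc1)(c1ccccc1)c1ccccc1.[Br-])
Why: Wittig methylenation with the non-stabilised ylide at low temperature converts the hindered aldehyde into the C9 vinyl group faster than enolisation or retro-aldol cleavage.

Step 12
Reactants: 21 3α-acetoxy-18-[diisopropyl(methoxy)silyloxy]-13,14,15,16-tetranorlabd-11-en-8β-ol; 22 chloroprene (2-chlorobuta-1,3-diene)
Product: 24 3α-acetoxy-18-[diisopropyl(methoxy)silyloxy]labda-13(16),14-dien-8β-ol, via alkylborane 23 (not isolated)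
Conditions: 9-BBN-H (2.2 equiv), THF, rt; then 22, Pd(OAc)2 (5 mol %), SPhos, K3PO4, THF/H2O, 50 °C
Reagents that add atoms: none
Why: Anti-Markovnikov hydroboration of the only alkene gives the primary alkylborane, and a B-alkyl Suzuki–Miyaura coupling with the vinylic carbon–chlorine bond of chloroprene forms C12–C13 and delivers the 2-substituted buta-1,3-diene directly, under conditions the acetate and tertiary alcohol tolerate.

Step 13
Reactants: 24 3α-acetoxy-18-[diisopropyl(methoxy)silyloxy]labda-13(16),14-dien-8β-ol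
Product: 25 (3R,4S,5S,8S,9R,10R)-8,18-dihydroxylabda-13(16),14-dien-3-yl acetate
Conditions: HF·pyridine, pyridine/THF, 0 °C → rt
Reagents that add atoms: none
Why: Fluoride-mediated desilylation under buffered, non-basic conditions frees the C18 alcohol without acetyl migration from O3 and without harming the diene or the tertiary alcohol.

**Compound list**

1 | (R)-(−)-carvone, (5R)-2-methyl-5-(prop-1-en-2-yl)cyclohex-2-en-1-one | CC1=CC[C@H](CC1=O)C(=C)C | starting material
2 | (5R,6S)-2,6-dimethyl-5-(prop-1-en-2-yl)cyclohex-2-en-1-one (methyl trans to isopropenyl) | CC1=CC[C@H]([C@H](C)C1=O)C(=C)C | intermediate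
3 | lithium alkoxide of (5S,6R)-6-(hydroxymethyl)-2,6-dimethyl-5-(prop-1-en-2-yl)cyclohex-2-en-1-one | CC1=CC[C@H]([C@](C)(CO[Li])C1=O)C(=C)C | intermediate
4 | (5S,6R)-2,6-dimethyl-5-(prop-1-en-2-yl)-6-[(triethylsilyloxy)methyl]cyclohex-2-en-1-one (CH2OSi trans, CH3 cis to isopropenyl) | CC1=CC[C@H]([C@](C)(CO[Si](CC)(CC)CC)C1=O)C(=C)C | intermediate
5 | 5-(1-hydroperoxy-1-methoxyethyl) analogue of 4 (ring configuration as in 4, both epimers at the peroxyketal carbon) | CC1=CC[C@H]([C@](C)(CO[Si](CC)(CC)CC)C1=O)C(C)(OC)OO | intermediate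
6 | (1R,2S)-2,4-dimethyl-3-oxo-2-[(triethylsilyloxy)methyl]cyclohex-4-en-1-yl acetate | CC1=CC[C@@H](OC(C)=O)[C@](C)(CO[Si](CC)(CC)CC)C1=O | intermediate
7 | lithium enolate from 1,4-reduction of 6 (O–Li on C5, C5=C10) | CC1=C(O[Li])[C@@](C)(CO[Si](CC)(CC)CC)[C@H](OC(C)=O)CC1 | intermediate
8 | (1R,2S)-2,4-dimethyl-2-[(triethylsilyloxy)methyl]-3-(trifluoromethylsulfonyloxy)cyclohex-3-en-1-yl acetate | CC1=C(OS(=O)(=O)C(F)(F)F)[C@@](C)(CO[Si](CC)(CC)CC)[C@H](OC(C)=O)CC1 | intermediate
9 | (1R,2S)-3-ethenyl-2,4-dimethyl-2-[(triethylsilyloxy)methyl]cyclohex-3-en-1-yl acetate | CC1=C(C=C)[C@@](C)(CO[Si](CC)(CC)CC)[C@H](OC(C)=O)CC1 | intermediate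
10 | (1R,2S)-3-ethenyl-2-(hydroxymethyl)-2,4-dimethylcyclohex-3-en-1-yl acetate | CC1=C(C=C)[C@@](C)(CO)[C@H](OC(C)=O)CC1 | intermediate
11 | buta-2,3-dienoic acid | C=C=CC(=O)O | starting material
12 | chloro(diisopropyl)silyl ether of 10 | CC1=C(C=C)[C@@](C)(CO[Si](Cl)(C(C)C)C(C)C)[C@H](OC(C)=O)CC1 | intermediate
13 | diisopropylsilyl-tethered triene: silyl ether of 10 and silyl ester of 11 on one silicon | CC1=C(C=C)[C@@](C)(CO[Si](OC(=O)C=C=C)(C(C)C)C(C)C)[C@H](OC(C)=O)CC1 | intermediate
14 | bridged cycloadduct: 3α-acetoxy-pentanorlabda-5,8(17)-diene with an O18–Si(i-Pr)2–O–C11(=O) bridge on the β face | O=C1O[Si](C(C)C)(C(C)C)OC[C@@]2(C)[C@H](OC(C)=O)CC[C@]3(C)C2=CCC(=C)[C@H]13 | intermediate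
15 | 3α-acetoxy-18-[diisopropyl(methoxy)silyloxy]-12,13,14,15,16-pentanorlabda-5,8(17)-dien-11-oic acid (9β-CO2H, 10α-CH3, 4α-CH3) | OC(=O)[C@@H]1[C@]2(C)CC[C@@H](OC(C)=O)[C@](C)(CO[Si](OC)(C(C)C)C(C)C)C2=CCC1=C | intermediate
16 | 17-(acetoxymercurio)-8β-hydroxy adduct of 15 | OC(=O)[C@@H]1[C@]2(C)CC[C@@H](OC(C)=O)[C@](C)(CO[Si](OC)(C(C)C)C(C)C)C2=CC[C@]1(C[Hg]OC(C)=O)O | intermediate
17 | 3α-acetoxy-8β-hydroxy-18-[diisopropyl(methoxy)silyloxy]-12,13,14,15,16-pentanorlabd-5-en-11-oic acid (8α-CH3) | OC(=O)[C@@H]1[C@]2(C)CC[C@@H](OC(C)=O)[C@](C)(CO[Si](OC)(C(C)C)C(C)C)C2=CC[C@]1(C)O | intermediate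
18 | 3α-acetoxy-8β-hydroxy-18-[diisopropyl(methoxy)silyloxy]-12,13,14,15,16-pentanorlabdan-11-oic acid (5β-H) | OC(=O)[C@@H]1[C@]2(C)CC[C@@H](OC(C)=O)[C@](C)(CO[Si](OC)(C(C)C)C(C)C)[C@H]2CC[C@]1(C)O | intermediate
19 | 3α-acetoxy-18-[diisopropyl(methoxy)silyloxy]-12,13,14,15,16-pentanorlabdane-8β,11-diol | OC[C@@H]1[C@]2(C)CC[C@@H](OC(C)=O)[C@](C)(CO[Si](OC)(C(C)C)C(C)C)[C@H]2CC[C@]1(C)O | intermediate
20 | 3α-acetoxy-8β-hydroxy-18-[diisopropyl(methoxy)silyloxy]-12,13,14,15,16-pentanorlabdan-11-al | O=C[C@@H]1[C@]2(C)CC[C@@H](OC(C)=O)[C@](C)(CO[Si](OC)(C(C)C)C(C)C)[C@H]2CC[C@]1(C)O | intermediate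
21 | 3α-acetoxy-18-[diisopropyl(methoxy)silyloxy]-13,14,15,16-tetranorlabd-11-en-8β-ol | C=C[C@@H]1[C@]2(C)CC[C@@H](OC(C)=O)[C@](C)(CO[Si](OC)(C(C)C)C(C)C)[C@H]2CC[C@]1(C)O | intermediate
22 | chloroprene, 2-chlorobuta-1,3-diene | C=CC(Cl)=C | starting material
23 | B-(C12-alkyl)-9-borabicyclo[3.3.1]nonane from 21 | C(CB1C2CCCC1CCC2)[C@@H]1[C@]2(C)CC[C@@H](OC(C)=O)[C@](C)(CO[Si](OC)(C(C)C)C(C)C)[C@H]2CC[C@]1(C)O | intermediate
24 | 3α-acetoxy-18-[diisopropyl(methoxy)silyloxy]labda-13(16),14-dien-8β-ol | C=CC(=C)CC[C@@H]1[C@]2(C)CC[C@@H](OC(C)=O)[C@](C)(CO[Si](OC)(C(C)C)C(C)C)[C@H]2CC[C@]1(C)O | intermediate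
25 | (3R,4S,5S,8S,9R,10R)-8,18-dihydroxylabda-13(16),14-dien-3-yl acetate (3α-OAc, 4α-CH3, 4β-CH2OH, 5β-H, 8β-OH, 9β side chain, 10α-CH3) | C=CC(=C)CC[C@@H]1[C@]2(C)CC[C@@H](OC(C)=O)[C@](C)(CO)[C@H]2CC[C@]1(C)O | target

**Step count and risk**

Total step count: 13. Longest linear sequence: 13 steps (1 → 25).

The three steps most likely to fail:

Step 6 is the main risk. The cycloaddition must form a bond at the fully substituted C10 terminus of a diene that is crowded in its s-cis form, and this exact silyl ether/silyl ester tether is without close precedent. As a fallback, set out from 9, isolated before the acid work-up of step 5, and heat it with 11 without a tether (PhMe, 110 °C). Facial and endo control will be lower and the isomers must be separated to obtain 3α-acetoxy-18-(triethylsilyloxy)-12,13,14,15,16-pentanorlabda-5,8(17)-dien-11-oic acid F1. AcOH/THF/H2O then gives the corresponding 18-hydroxy acid F2, and i-Pr2SiCl2/imidazole followed by MeOH converts it into 15, where the route is rejoined.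

Step 7 is the second risk. The C8 configuration rests on steric and neighbouring-group arguments, and the acetate must survive the basic demercuration. As a fallback, set out from 15 and use iodolactonisation (iodine, NaHCO3) through the 9β-carboxylate, which delivers oxygen to C8 intramolecularly and gives the 17-iodo-11,8β-olide of the Δ5 series F3. Hydrogenation over Pd(OH)2/C with Et3N removes the iodine and saturates C5=C6 to give the saturated 11,8β-olide F4, and LiBH4 opens this β-lactone to diol 19.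

Step 11 is the third risk. The hindered β-hydroxy aldehyde can undergo retro-aldol cleavage or epimerise at C9 under the basic ylide. As a fallback, set out from 19 and silylate both hydroxyls (Me3SiOTf, 2,6-lutidine) to the 8,11-bis(trimethylsilyl) ether F5. Swern oxidation acts directly on the primary silyl ether and gives the 8-O-trimethylsilyl aldehyde F6, which cannot undergo retro-aldol cleavage. Wittig methylenation gives the 8-O-trimethylsilyl vinyl compound F7, and AcOH/THF/H2O removes the tertiary silyl ether to rejoin the route at 21.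

Further compounds
F1 | step 6 | 3α-acetoxy-18-(triethylsilyloxy)-12,13,14,15,16-pentanorlabda-5,8(17)-dien-11-oic acid | OC(=O)[C@@H]1[C@]2(C)CC[C@@H](OC(C)=O)[C@](C)(CO[Si](CC)(CC)CC)C2=CCC1=C
F2 | step 6 | 3α-acetoxy-18-hydroxy-12,13,14,15,16-pentanorlabda-5,8(17)-dien-11-oic acid | OC(=O)[C@@H]1[C@]2(C)CC[C@@H](OC(C)=O)[C@](C)(CO)C2=CCC1=C
F3 | step 7 | 3α-acetoxy-17-iodo-18-[diisopropyl(methoxy)silyloxy]-12,13,14,15,16-pentanorlabd-5-en-11,8β-olide | O=C1[C@@H]2[C@]3(C)CC[C@@H](OC(C)=O)[C@](C)(CO[Si](OC)(C(C)C)C(C)C)C3=CC[C@]2(CI)O1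
F4 | step 7 | 3α-acetoxy-18-[diisopropyl(methoxy)silyloxy]-12,13,14,15,16-pentanorlabdan-11,8β-olide (5β-H) | O=C1[C@@H]2[C@]3(C)CC[C@@H](OC(C)=O)[C@](C)(CO[Si](OC)(C(C)C)C(C)C)[C@H]3CC[C@]2(C)O1
F5 | step 11 | 8,11-bis(trimethylsilyl) ether of 19 | C[Si](C)(C)OC[C@@H]1[C@]2(C)CC[C@@H](OC(C)=O)[C@](C)(CO[Si](OC)(C(C)C)C(C)C)[C@H]2CC[C@]1(C)O[Si](C)(C)C
F6 | step 11 | 8-O-trimethylsilyl ether of 20 | O=C[C@@H]1[C@]2(C)CC[C@@H](OC(C)=O)[C@](C)(CO[Si](OC)(C(C)C)C(C)C)[C@H]2CC[C@]1(C)O[Si](C)(C)C
F7 | step 11 | 8-O-trimethylsilyl ether of 21 | C=C[C@@H]1[C@]2(C)CC[C@@H](OC(C)=O)[C@](C)(CO[Si](OC)(C(C)C)C(C)C)[C@H]2CC[C@]1(C)O[Si](C)(C)C
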